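**Remark (assumption on the chemistry):** atoms carry clerodane labels (C1–C19, furan C13–C16); β is the face of ring B that holds the C8 and C9 methyl groups and C19, α is the other face; compounds 1, 6, 12, 21, 28 and 29 are taken to be purchasable.

## Analysis of the target

The target is a rearranged clerodane built from ring A (C1–C5, C10, with C3=C4), ring B (C5–C10), a seven-membered ring C (C1, C10, C9, C11, C12, C13, C16) fused to a furan (C13–C16), and a γ-lactone (C4–C18–O–C19–C5) that shares C4–C5 with ring A. There are six stereocentres (C1, C5, C7, C8, C9, C10), of which C5, C9 and C10 are contiguous and fully substituted. C19, the C9 methyl and the C7 acetate are all axial on the β face of ring B, the C8 methyl is equatorial β, and the C10 hydroxyl is axial α, so rings A/B and B/C are trans-fused; C1 carries its hydrogen β. The furan is sensitive to acid, oxidants and electrophilic halogen, and the furyl ketone at C12 acidifies C11 and, through the furan, C1. Because the C10 hydroxyl is β to C1, the molecule is a vinylogous aldol that can dehydrate or cleave once C1 is deprotonated. The alkylidene lactone is a Michael acceptor and the axial acetate is hindered. The difficulty lies in the three adjacent quaternary carbons, the crowded β face, and a ring C whose C1 methylene becomes very acidic as soon as C10 and C12 are both ketones. The strategy rests on one feature: C4, the α-carbon of an α-alkylidene γ-lactone, is bonded to quaternary C5, C5 also carries the lactone methylene C19, and C6 is a methylene next to oxygenated C7. This is the pattern left by a 5-exo carbopalladation of a C5=C6 alkene by an alkenylpalladium at C4 tethered through the C19 ester, ended by β-hydride elimination toward C7.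

## Retrosynthetic reasoning

**Ring A, C1–C2.** Ring A of 41 is opened last at C1–C2, the one ring bond that an extended enolate through the furan (C12 ketone, C13=C16, C1) can make by displacing an allylic leaving group at C2. This gives bromide 39, which needs C2 cis to C5 on the exocyclic alkene. The C10 oxygen is β to the C1 carbanion, so it cannot be an ether or silyl ether (it would be eliminated) and must be an alkoxide that does not alkylate; it is held as the magnesium alkoxide 40. Bromide 39 comes from allylic alcohol 38, and 38 from 37 by one acidic deprotection that also unmasks C12. The C2 oxygen is therefore carried from the start instead of being introduced by allylic oxidation next to a furan.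

**C7 acetate.** The axial acetate of 37 is traced to the C7 ketone 35. Reduction must come from the α side, which the axial C19 and C9 methyl enforce. Ketone 35 is the hydrolysis product of silyl enol ether 34.

**Key disconnection, C4–C5 and the lactone.** Enol ether 34 is cut at C4–C5, the bond between the lactone α-carbon and the quaternary centre. Going forward, the alkenyl iodide of ester 33 must add to C5 of the C5=C6 alkene on the α face and the metal must leave by taking the C7 hydrogen. This one step makes the quaternary centre C5, the lactone and a ketone equivalent at C7.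

**Ester bond.** 33 is the ester of allylic diol 27 with iodo acid 32. Acid 32, with the (Z) geometry that becomes the C2-cis-to-C5 alkylidene, comes from aldehyde 28 and ylide 29 through ester 31.

**Ring B, C5=C6.** The trisubstituted alkene of 27 is cut by metathesis to triene 26 (from 25), which has a 1,1-disubstituted alkene on C10 and a vinyl group on C7. This keeps ring B out of the synthesis until C10 has been set.

**C5–C10.** Carbinol 25 is cut to ring C ketone 20 and bromide 22 (from 21). The cut is made here because, in the seven-membered ketone, C1 and C11 are tied together and the branched C8 arm on C9 blocks one face, so an external nucleophile sets C10 with the trans B/C relationship that an intramolecular closure would not give. C12 has to be masked at this point (dioxolane), otherwise C1 is too acidic and C12 competes as an electrophile.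

**Ring C, C1–C16 and C1–C10.** Ketone 20 is opened at C1–C16 to methyl ketone 19. Its only enolisable position is C1, so an enolate arylation by the chlorofuran is regiochemically unambiguous. 19 comes from hydroxy ketone 18, and 18 from lactone 17 by addition of a one-carbon nucleophile, so the lactone carbonyl is C10 and the lactone oxygen is the C7 oxygen.

**C12–C13.** Ketal 17 comes from ketone 16, which is cut between C12 and C13 to Weinreb amide 11 and the lithiated form of chlorofuran 14 (from 12).

**Stereotriad C7–C8–C9.** Lactone 11 comes from 9 and 8, and 8 from 5 and bromoacetamide 6. Lactone 5 comes from 3, 3 from 2, and 2 from butenolide 1. The single stereocentre of 1 (C7) controls C8 by conjugate addition and C9 by two enolate alkylations in the right order, all on a five-membered ring where facial control is dependable.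

## Alternatives that were turned down

**Alternative 1:** The disconnection is C1–C16 of ring C. In the forward direction the C10 silyl enol ether A2 would be oxidised at a carbon anode, and the resulting radical cation would be trapped by the furan α-carbon C16 to give cycloheptanone A1, with C12 as a dioxolane and the whole C9 arm (C8 to C5, C19 silyl ether, methyl ester) in place. In its favour, the ring closure uses the unfunctionalised furan C–H, needs no halofuran and no noble metal, and A1 already carries C5 and C19. On these points it is as good as or better than the chosen ring C closure (step 12), and A1 is close in structure to ketone 20. Against it, after A1 ring B must be closed by an ester enolate aldol onto the C10 ketone. This must create the vicinal quaternary pair C5/C10 in one step while the furfuryl C1–H is the more acidic site. Such closures onto a ring ketone normally give the cis-fused carbinol, whereas the target has C19 and the C10 hydroxyl anti. Ring A and the alkylidene would then have to be made from a saturated ester. The chosen strategy sets C10 by an intermolecular addition under Felkin–Anh control and C5 separately, with face control, in the Heck step.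

**Alternative 2:** The disconnection is C5–C10 and C3–C4 together. In the forward direction the 2-alkylfuran A4, whose α-carbon becomes C10, would add as a diene across its tethered butenolide alkene (C4=C5) to give the exo oxanorbornene A3 with an oxygen bridge from C10 to C3. In its favour, one thermal step makes quaternary C5, the C10 oxygen and rings A and B, and opening the bridge by elimination from the lactone α-position would unveil both the C10 hydroxyl and C3=C4. In bond count per step this beats the chosen route. Against it, furan Diels–Alder reactions are reversible and slow when the dienophile is trisubstituted and the new bond joins two fully substituted carbons next to quaternary C9, and endo/exo and facial selectivity would have to set C5 and C10 against C9 at once. The furan is also consumed, so the target's own furan, all of ring C, the C12 ketone and the C1 stereocentre would have to be built late on a C1=C2 alkene. The chosen strategy has ring C and the furan in place early and uses ring C as the control element for C10.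

**Alternative 3:** The disconnection is C4–C5 and C1–C10 of ring A. In the forward direction the enolate of ring B ketone A6 would add at C5 to ynone ester A7, and the resulting C1 enolate would close onto the C10 ketone to give ketol A5 (C2 ketone, C3=C4 ester, bromofuryl on C1). In its favour it is convergent, makes two C–C bonds and ring A in one flask, and brings C3=C4 at the right oxidation level. On convergence it is stronger than the chosen route. Against it, the aldol half closes a six-membered ring onto a ring ketone, which normally places the hydroxyl syn to the angular C19, opposite to the target. The face of C5 alkylation against C9 is uncertain. A5 is a β-hydroxy ketone that can dehydrate or cleave. The extra C2 ketone must be removed without touching the enoate, and ring C still has to be closed. The chosen strategy carries no extra oxygen and fixes C10 before C5.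

Key step: step 20

## Steps

Step 1
Reactants: 1 (S)-5-(hydroxymethyl)furan-2(5H)-one
Product: 2 (S)-5-{[(tert-butyldimethylsilyl)oxy]methyl}furan-2(5H)-one
Conditions: TBSCl, imidazole, CH2Cl2, 0 °C → rt
Reagents that add atoms: tert-butyldimethylsilyl chloride, CC(C)(C)[Si](C)(C)Cl
Why: Imidazole-promoted silylation of the primary alcohol; the bulky silyloxymethyl group (C6) on C7 becomes the control element of the lactone template.

Step 2
Reactants: 2 (S)-5-{[(tert-butyldimethylsilyl)oxy]methyl}furan-2(5H)-one
Product: 3 (4S,5S)-5-{[(tert-butyldimethylsilyl)oxy]methyl}-4-methyloxolan-2-one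
Conditions: Me2CuLi (from MeLi and CuI), Et2O, −78 → −40 °C; aq. NH4Cl
Reagents that add atoms: lithium dimethylcuprate, [Li+].C[Cu-]C
Why: Conjugate addition of a Gilman cuprate to a γ-substituted butenolide; the methyl group should enter C8 anti to the C7 substituent, which fixes the C7/C8 relationship of the target (oxygen and methyl cis on ring B).

Step 3
Reactants: 3 (4S,5S)-5-{[(tert-butyldimethylsilyl)oxy]methyl}-4-methyloxolan-2-one
Product: 5 (3S,4S,5S)-5-{[(tert-butyldimethylsilyl)oxy]methyl}-3,4-dimethyloxolan-2-one, via C9 lithium enolate 4 (not isolated)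
Conditions: LiN(i-Pr)2, THF, −78 °C; MeI, −78 → −40 °C
Reagents that add atoms: iodomethane, CI
Why: Lactone enolate alkylation; the methyl group is expected anti to the C8 methyl, but this centre is flattened again in step 4, so its configuration is of no consequence.

Step 4
Reactants: 5 (3S,4S,5S)-5-{[(tert-butyldimethylsilyl)oxy]methyl}-3,4-dimethyloxolan-2-one; 6 2-bromo-N-methoxy-N-methylacetamide
Product: 8 2-[(3S,4S,5S)-5-{[(tert-butyldimethylsilyl)oxy]methyl}-3,4-dimethyl-2-oxooxolan-3-yl]-N-methoxy-N-methylacetamide, via tetrasubstituted lithium enolate 7 (not isolated)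
Conditions: LiN(i-Pr)2, THF–DMPU, −78 °C; then 6, −78 → −20 °C
Reagents that add atoms: none
Why: Alkylation of a tetrasubstituted lactone enolate by an α-bromo amide; the electrophile should approach C9 anti to the neighbouring C8 methyl, which leaves the two methyl groups cis and places C11 and C12 (as a Weinreb amide) on the other face, so the quaternary centre C9 is set.

Step 5
Reactants: 8 2-[(3S,4S,5S)-5-{[(tert-butyldimethylsilyl)oxy]methyl}-3,4-dimethyl-2-oxooxolan-3-yl]-N-methoxy-N-methylacetamide
Product: 9 2-[(3S,4S,5S)-5-(hydroxymethyl)-3,4-dimethyl-2-oxooxolan-3-yl]-N-methoxy-N-methylacetamide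
Conditions: HF·pyridine, THF, 0 °C → rt
Reagents that add atoms: none
Why: Fluoride cleavage of the primary silyl ether; the acidic fluoride source avoids an alkoxide that could translactonise, and lactone and Weinreb amide are inert.

Step 6
Reactants: 9 2-[(3S,4S,5S)-5-(hydroxymethyl)-3,4-dimethyl-2-oxooxolan-3-yl]-N-methoxy-N-methylacetamide
Product: 11 2-[(3S,4S,5R)-5-ethenyl-3,4-dimethyl-2-oxooxolan-3-yl]-N-methoxy-N-methylacetamide, via C6 aldehyde 10 (not isolated)
Conditions: Dess–Martin periodinane, pyridine, CH2Cl2, 0 °C; filtration; then Ph3P=CH2 (from Ph3PCH3Br and KN(SiMe3)2), THF, −78 → 0 °C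
Reagents that add atoms: methylenetriphenylphosphorane, C=P(c1ccccc1)(c1ccccc1)c1ccccc1
Why: Dess–Martin oxidation followed by Wittig methylenation turns C6 into the vinyl group needed for metathesis; the α-oxygenated aldehyde is not stored and meets the ylide at low temperature so that C7 should not epimerise, and lactone and amide are much less electrophilic than the aldehyde.

Step 7
Reactants: 12 3-bromofuran
Product: 14 3-bromo-2-chlorofuran, via 3-bromo-2-lithiofuran 13 (not isolated)
Conditions: LiN(i-Pr)2, THF, −78 °C; then C2Cl6, −78 °C → rt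
Reagents that add atoms: hexachloroethane, ClC(Cl)(Cl)C(Cl)(Cl)Cl
Why: Directed deprotonation of 3-bromofuran at the α position next to bromine and electrophilic chlorination of the lithio species; the chlorine is the later handle on C16.

Step 8
Reactants: 14 3-bromo-2-chlorofuran; 11 2-[(3S,4S,5R)-5-ethenyl-3,4-dimethyl-2-oxooxolan-3-yl]-N-methoxy-N-methylacetamide
Product: 16 (3S,4S,5R)-3-[2-(2-chlorofuran-3-yl)-2-oxoethyl]-5-ethenyl-3,4-dimethyloxolan-2-one, via 2-chloro-3-lithiofuran 15 (not isolated)
Conditions: n-BuLi, Et2O–THF, −78 °C; then 11, −78 °C; aq. NH4Cl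
Reagents that add atoms: none
Why: Bromine–lithium exchange (much faster than chlorine exchange) and acylation of the furyllithium by the Weinreb amide form C12–C13; the chelated adduct prevents over-addition and the hindered lactone carbonyl should not compete at −78 °C.

Step 9
Reactants: 16 (3S,4S,5R)-3-[2-(2-chlorofuran-3-yl)-2-oxoethyl]-5-ethenyl-3,4-dimethyloxolan-2-one
Product: 17 (3S,4S,5R)-3-{[2-(2-chlorofuran-3-yl)-1,3-dioxolan-2-yl]methyl}-5-ethenyl-3,4-dimethyloxolan-2-one
Conditions: Me3SiOCH2CH2OSiMe3, Me3SiOTf (cat.), CH2Cl2, −78 → −20 °C; pyridine quench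
Reagents that add atoms: 1,2-bis(trimethylsilyloxy)ethane, C[Si](C)(C)OCCO[Si](C)(C)C
Why: Ketalisation under aprotic silyl triflate catalysis, mild enough for the furan; the dioxolane masks C12 so that C1 is later only an ordinary furfuryl ketone position and C12 cannot accept a nucleophile.

Step 10
Reactants: 17 (3S,4S,5R)-3-{[2-(2-chlorofuran-3-yl)-1,3-dioxolan-2-yl]methyl}-5-ethenyl-3,4-dimethyloxolan-2-one
Product: 18 (3S,4S,5R)-3-{[2-(2-chlorofuran-3-yl)-1,3-dioxolan-2-yl]methyl}-5-hydroxy-3,4-dimethylhept-6-en-2-one (in equilibrium with its lactol)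
Conditions: MeLi, THF, −78 → −40 °C; aq. NH4Cl
Reagents that add atoms: methyllithium, [Li]C
Why: Mono-addition of an organolithium to a lactone (the cyclic lithium hemiketal resists a second addition); the lactone carbonyl becomes the C10 ketone, the new methyl is C1, and the ring oxygen is released as the C7 hydroxyl.

Step 11
Reactants: 18 (3S,4S,5R)-3-{[2-(2-chlorofuran-3-yl)-1,3-dioxolan-2-yl]methyl}-5-hydroxy-3,4-dimethylhept-6-en-2-one
Product: 19 (3S,4S,5R)-5-[(tert-butyldimethylsilyl)oxy]-3-{[2-(2-chlorofuran-3-yl)-1,3-dioxolan-2-yl]methyl}-3,4-dimethylhept-6-en-2-one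
Conditions: TBSCl, imidazole, DMF, rt
Reagents that add atoms: tert-butyldimethylsilyl chloride, CC(C)(C)[Si](C)(C)Cl
Why: Silylation of the secondary allylic alcohol traps the open hydroxy ketone form and installs the C7 silyl ether that the key step later turns into an enol ether.

Step 12
Reactants: 19 (3S,4S,5R)-5-[(tert-butyldimethylsilyl)oxy]-3-{[2-(2-chlorofuran-3-yl)-1,3-dioxolan-2-yl]methyl}-3,4-dimethylhept-6-en-2-one
Product: 20 ring C ketone (6S)-6-[(2S,3R)-3-(tert-butyldimethylsilyloxy)pent-4-en-2-yl]-6-methyl-5,6-dihydrospiro[cyclohepta[b]furan-4,2'-[1,3]dioxolan]-7(8H)-one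
Conditions: Pd2(dba)3, XPhos, NaOt-Bu, toluene, 80 °C
Reagents that add atoms: none
Why: Palladium-catalysed intramolecular α-arylation of a ketone enolate forms C1–C16 and closes the seven-membered ring C; the methyl ketone can enolise only toward C1 because C9 is quaternary, so the regiochemistry is unambiguous.

Step 13
Reactants: 21 2-bromoprop-2-en-1-ol
Product: 22 [(2-bromoprop-2-en-1-yl)oxy](tert-butyl)dimethylsilane
Conditions: TBSCl, imidazole, CH2Cl2, 0 °C → rt
Reagents that add atoms: tert-butyldimethylsilyl chloride, CC(C)(C)[Si](C)(C)Cl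
Why: Silyl protection of the allylic alcohol so that the bromide can be converted into an alkenyl organometallic carrying C5 and C19.

Step 14
Reactants: 20 ring C ketone (6S)-6-[(2S,3R)-3-(tert-butyldimethylsilyloxy)pent-4-en-2-yl]-6-methyl-5,6-dihydrospiro[cyclohepta[b]furan-4,2'-[1,3]dioxolan]-7(8H)-one; 22 [(2-bromoprop-2-en-1-yl)oxy](tert-butyl)dimethylsilane
Product: 25 (6S,7S)-7-[3-(tert-butyldimethylsilyloxy)prop-1-en-2-yl]-6-[(2S,3R)-3-(tert-butyldimethylsilyloxy)pent-4-en-2-yl]-6-methyl-5,6,7,8-tetrahydrospiro[cyclohepta[b]furan-4,2'-[1,3]dioxolan]-7-ol (C5 syn to the C9 methyl; C10 hydroxyl anti to it), via alkenyllithium 23 (not isolated), via alkenylcerium dichloride 24 (not isolated)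
Conditions: 22, t-BuLi (2 equiv), Et2O, −78 °C; CeCl3, THF, −78 °C; then 20, −78 → −40 °C; aq. NH4Cl
Reagents that add atoms: none
Why: Bromine–lithium exchange, transmetalation to the weakly basic organocerium reagent and 1,2-addition form C5–C10 while enolisation at the furfuryl C1 is suppressed. The new stereocentre C10 is set by a Felkin–Anh approach: with C1 and C11 tied together in ring C, the reagent comes in anti to the branched C8 arm on C9, so C5 ends syn to the C9 methyl and the hydroxyl anti to it, as the trans B/C fusion requires.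

Step 15
Reactants: 25 (6S,7S)-7-[3-(tert-butyldimethylsilyloxy)prop-1-en-2-yl]-6-[(2S,3R)-3-(tert-butyldimethylsilyloxy)pent-4-en-2-yl]-6-methyl-5,6,7,8-tetrahydrospiro[cyclohepta[b]furan-4,2'-[1,3]dioxolan]-7-ol
Product: 26 (6S,7S)-7-(3-hydroxyprop-1-en-2-yl)-6-[(2S,3R)-3-(tert-butyldimethylsilyloxy)pent-4-en-2-yl]-6-methyl-5,6,7,8-tetrahydrospiro[cyclohepta[b]furan-4,2'-[1,3]dioxolan]-7-ol
Conditions: HF·pyridine, pyridine, THF, 0 °C
Reagents that add atoms: none
Why: Selective cleavage of the primary allylic silyl ether with buffered fluoride; the hindered secondary C7 silyl ether and the dioxolane should survive.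

Step 16
Reactants: 26 (6S,7S)-7-(3-hydroxyprop-1-en-2-yl)-6-[(2S,3R)-3-(tert-butyldimethylsilyloxy)pent-4-en-2-yl]-6-methyl-5,6,7,8-tetrahydrospiro[cyclohepta[b]furan-4,2'-[1,3]dioxolan]-7-ol
Product: 27 ring B/ring C/furan allylic diol (C5=C6; C5 hydroxymethyl C19; 7β-silyloxy; 8β-methyl; 9β-methyl; 10α-hydroxyl; C12 dioxolane)
Conditions: second-generation Grubbs catalyst RuCl2(=CHPh)(H2IMes)(PCy3), CH2Cl2, 40 °C
Reagents that add atoms: none
Why: Ring-closing metathesis of the 1,1-disubstituted alkene on C10 with the vinyl group on C7 forms C5=C6 and closes ring B trans-fused to ring C; free allylic hydroxyls are tolerated and no other alkene can compete.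

Step 17
Reactants: 28 [(tert-butyldimethylsilyl)oxy]acetaldehyde; 29 ethyl (triphenyl-λ5-phosphanylidene)acetate
Product: 31 ethyl (Z)-4-[(tert-butyldimethylsilyl)oxy]-2-iodobut-2-enoate, via iodo ylide 30 (not isolated)
Conditions: 29, N-iodosuccinimide, MeCN, −20 °C; then 28, −20 °C → rt
Reagents that add atoms: N-iodosuccinimide, O=C1CCC(=O)N1I
Why: Iodination of the stabilised ylide followed by Wittig olefination; the ester ends trans to the C2 substituent, which is the (Z)-2-iodo enoate, and the C2 oxygen needed for ring A is present from the start.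

Step 18
Reactants: 31 ethyl (Z)-4-[(tert-butyldimethylsilyl)oxy]-2-iodobut-2-enoate
Product: 32 (Z)-4-[(tert-butyldimethylsilyl)oxy]-2-iodobut-2-enoic acid
Conditions: LiOH, THF–H2O, 0 °C; then aq. HCl to pH 4
Reagents that add atoms: lithium hydroxide, [Li+].[OH-]
Why: Saponification of the ethyl ester; the alkenyl iodide and the primary silyl ether are stable to cold hydroxide and brief mild acidification.

Step 19
Reactants: 27 ring B/ring C/furan allylic diol; 32 (Z)-4-[(tert-butyldimethylsilyl)oxy]-2-iodobut-2-enoic acid
Product: 33 Heck precursor: (Z)-4-(silyloxy)-2-iodobut-2-enoate of the C19 hydroxyl of 27 (10α-hydroxyl free; 7β-silyloxy; C12 dioxolane)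
Conditions: N,N'-dicyclohexylcarbodiimide, 4-(dimethylamino)pyridine (cat.), CH2Cl2, 0 °C → rt
Reagents that add atoms: none
Why: Carbodiimide esterification of the primary allylic alcohol; the tertiary C10 hydroxyl, flanked by two fully substituted carbons, should not be acylated.

Step 20
Reactants: 33 Heck precursor
Product: 34 (E)-alkylidene spirolactone on quaternary C5 with C6=C7 silyl enol ether (C2 silyloxy cis to C5; 10α-hydroxyl; C12 dioxolane)
Conditions: Pd(OAc)2, PPh3, Et3N, MeCN, 80 °C
Reagents that add atoms: none
Why: Zerovalent palladium, formed in the flask from Pd(OAc)2 and PPh3, inserts into the C4–I bond of 33 with retention of the (Z) geometry. After rotation of the ester into its s-cis form, the alkenylpalladium species (divalent palladium) adds syn across C5=C6 in a 5-exo-trig carbopalladation that forms C4–C5 and closes the γ-lactone (C4–C18–O–C19–C5); this is the only mode that puts carbon on C5. The closest known reaction type is the intramolecular Heck cyclisation of α-halo acrylate esters and amides onto trisubstituted cycloalkenes with formation of a quaternary centre. The new stereocentre C5 is controlled by the face of attack: the β face of C5=C6 is screened by the axial C9 methyl and the pseudo-axial C7 silyloxy group, while the α face carries only the C10 hydroxyl, so C4 should enter α and C19 is pushed β. Palladium then sits on C6 on the α face; C5 has no hydrogen and the only syn β-hydrogen is the α C7–H, so elimination gives the C6=C7 silyl enol ether and the C7 stereocentre is given up for the reduction in step 22. The step needs 5-exo closure in preference to 6-endo closure and to ionisation of the allylic ester; the fast oxidative addition to the alkenyl iodide and the short tether secure this. Because the alkene geometry is kept, C2 lies cis to C5, as ring A requires.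

Step 21
Reactants: 34 (E)-alkylidene spirolactone with C6=C7 silyl enol ether
Product: 35 C7 ketone (C2 primary silyl ether and C12 dioxolane retained; 8β-methyl; 10α-hydroxyl)
Conditions: Bu4NF (1.05 equiv), AcOH, THF, −40 °C
Reagents that add atoms: none
Why: Buffered fluoride cleaves a silyl enol ether far faster than a primary alkyl silyl ether and releases the C7 ketone; C8 keeps its equatorial β methyl, the preferred arrangement next to the ketone.

Step 22
Reactants: 35 C7 ketone
Product: 37 7β-acetate (axial; C2 silyl ether and C12 dioxolane retained), via C7 lithium alkoxide 36 (not isolated)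
Conditions: LiBH(sec-Bu)3, THF, −78 °C; then Ac2O, 4-(dimethylamino)pyridine, −78 °C → rt
Reagents that add atoms: acetic anhydride, CC(=O)OC(C)=O
Why: The bulky hydride must attack C7 from the α side because the β face is closed by the axial C19 and C9 methyl, which gives the axial β alkoxide and sets C7. The alkoxide is acetylated in the same flask, since direct acylation of this hindered axial alcohol would be slow; the dioxolane keeps C12 out of the reduction.

Step 23
Reactants: 37 7β-acetate
Product: 38 allylic alcohol at C2 with free C12 ketone (7β-acetate; 10α-hydroxyl)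
Conditions: aq. HF, MeCN, 0 °C → rt
Reagents that add atoms: water, O
Why: One acidic operation removes the primary silyl ether and hydrolyses the labile furyl dioxolane; acetate and lactone are stable, and the C2 hydroxyl is trans to the lactone carbonyl and cannot translactonise.

Step 24
Reactants: 38 allylic alcohol at C2
Product: 39 allylic bromide at C2 (7β-acetate; 10α-hydroxyl; C12 ketone)
Conditions: CBr4, PPh3, CH2Cl2, −20 °C; used at once
Reagents that add atoms: carbon tetrabromide, BrC(Br)(Br)Br
Why: Appel bromination of the primary allylic alcohol under neutral conditions; the tertiary C10 hydroxyl does not react, and a bromide favours attack by carbon in the next step.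

Step 25
Reactants: 39 allylic bromide at C2
Product: 41 the target CNP0329797.2, via C10 chloromagnesium alkoxide 40 (not isolated)
Conditions: t-BuMgCl (1.0 equiv), THF, −78 °C; then LiN(SiMe3)2 (1.3 equiv), −78 → 0 °C; aq. NH4Cl
Reagents that add atoms: none
Why: Intramolecular C-alkylation of the extended enolate of the 2-alkyl-3-acylfuran (lateral deprotonation at C1) by the allylic bromide, 6-exo-tet, closes ring A; attack at C3 would be 5-endo-trig. The C10 oxygen is first turned into its chloromagnesium alkoxide, which is a poor nucleophile toward C2 and, unlike an ether, cannot be lost by β-elimination from the C1 carbanion. C2 can reach the planar C1 only from the α side next to the C10 oxygen, so the C1 hydrogen ends β and the stereocentre C1 is set by the ring closure.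

## Compound list

1 | (S)-5-(hydroxymethyl)furan-2(5H)-one | OC[C@H]1OC(=O)C=C1 | starting material
2 | (S)-5-{[(tert-butyldimethylsilyl)oxy]methyl}furan-2(5H)-one | CC(C)(C)[Si](C)(C)OC[C@H]1OC(=O)C=C1 | intermediate
3 | (4S,5S)-5-{[(tert-butyldimethylsilyl)oxy]methyl}-4-methyloxolan-2-one | CC(C)(C)[Si](C)(C)OC[C@H]1OC(=O)C[C@@H]1C | intermediate
4 | C9 lithium enolate of 3 | [Li+].CC(C)(C)[Si](C)(C)OC[C@H]1OC([O-])=C[C@@H]1C | intermediate
5 | (3S,4S,5S)-5-{[(tert-butyldimethylsilyl)oxy]methyl}-3,4-dimethyloxolan-2-one | CC(C)(C)[Si](C)(C)OC[C@H]1OC(=O)[C@@H](C)[C@@H]1C | intermediate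
6 | 2-bromo-N-methoxy-N-methylacetamide | CON(C)C(=O)CBr | starting material
7 | tetrasubstituted lithium enolate of 5 | [Li+].CC(C)(C)[Si](C)(C)OC[C@H]1OC([O-])=C(C)[C@@H]1C | intermediate
8 | 2-[(3S,4S,5S)-5-{[(tert-butyldimethylsilyl)oxy]methyl}-3,4-dimethyl-2-oxooxolan-3-yl]-N-methoxy-N-methylacetamide | CC(C)(C)[Si](C)(C)OC[C@H]1OC(=O)[C@@](C)(CC(=O)N(C)OC)[C@@H]1C | intermediate
9 | 2-[(3S,4S,5S)-5-(hydroxymethyl)-3,4-dimethyl-2-oxooxolan-3-yl]-N-methoxy-N-methylacetamide | OC[C@H]1OC(=O)[C@@](C)(CC(=O)N(C)OC)[C@@H]1C | intermediate
10 | 2-[(3S,4S,5S)-5-formyl-3,4-dimethyl-2-oxooxolan-3-yl]-N-methoxy-N-methylacetamide (C6 aldehyde) | O=C[C@H]1OC(=O)[C@@](C)(CC(=O)N(C)OC)[C@@H]1C | intermediate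
11 | 2-[(3S,4S,5R)-5-ethenyl-3,4-dimethyl-2-oxooxolan-3-yl]-N-methoxy-N-methylacetamide | C=C[C@H]1OC(=O)[C@@](C)(CC(=O)N(C)OC)[C@@H]1C | intermediate
12 | 3-bromofuran | Brc1ccoc1 | starting material
13 | 3-bromo-2-lithiofuran | [Li]c1occc1Br | intermediate
14 | 3-bromo-2-chlorofuran | Clc1occc1Br | intermediate
15 | 2-chloro-3-lithiofuran | [Li]c1ccoc1Cl | intermediate
16 | (3S,4S,5R)-3-[2-(2-chlorofuran-3-yl)-2-oxoethyl]-5-ethenyl-3,4-dimethyloxolan-2-one | C=C[C@H]1OC(=O)[C@@](C)(CC(=O)c2ccoc2Cl)[C@@H]1C | intermediate
17 | (3S,4S,5R)-3-{[2-(2-chlorofuran-3-yl)-1,3-dioxolan-2-yl]methyl}-5-ethenyl-3,4-dimethyloxolan-2-one | C=C[C@H]1OC(=O)[C@@](C)(CC2(OCCO2)c2ccoc2Cl)[C@@H]1C | intermediate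
18 | (3S,4S,5R)-3-{[2-(2-chlorofuran-3-yl)-1,3-dioxolan-2-yl]methyl}-5-hydroxy-3,4-dimethylhept-6-en-2-one | CC(=O)[C@@](C)(CC1(OCCO1)c1ccoc1Cl)[C@H](C)[C@H](O)C=C | intermediate
19 | (3S,4S,5R)-5-[(tert-butyldimethylsilyl)oxy]-3-{[2-(2-chlorofuran-3-yl)-1,3-dioxolan-2-yl]methyl}-3,4-dimethylhept-6-en-2-one | CC(=O)[C@@](C)(CC1(OCCO1)c1ccoc1Cl)[C@H](C)[C@H](O[Si](C)(C)C(C)(C)C)C=C | intermediate
20 | ring C ketone (6S)-6-[(2S,3R)-3-(tert-butyldimethylsilyloxy)pent-4-en-2-yl]-6-methyl-5,6-dihydrospiro[cyclohepta[b]furan-4,2'-[1,3]dioxolan]-7(8H)-one | O=C1Cc2occc2C2(OCCO2)C[C@@]1(C)[C@H](C)[C@H](O[Si](C)(C)C(C)(C)C)C=C | intermediate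
21 | 2-bromoprop-2-en-1-ol | OCC(Br)=C | starting material
22 | [(2-bromoprop-2-en-1-yl)oxy](tert-butyl)dimethylsilane | C=C(Br)CO[Si](C)(C)C(C)(C)C | intermediate
23 | [3-(tert-butyldimethylsilyloxy)prop-1-en-2-yl]lithium | [Li]C(=C)CO[Si](C)(C)C(C)(C)C | intermediate
24 | [3-(tert-butyldimethylsilyloxy)prop-1-en-2-yl]cerium dichloride | Cl[Ce](Cl)C(=C)CO[Si](C)(C)C(C)(C)C | intermediate
25 | (6S,7S)-7-[3-(tert-butyldimethylsilyloxy)prop-1-en-2-yl]-6-[(2S,3R)-3-(tert-butyldimethylsilyloxy)pent-4-en-2-yl]-6-methyl-5,6,7,8-tetrahydrospiro[cyclohepta[b]furan-4,2'-[1,3]dioxolan]-7-ol | C=C(CO[Si](C)(C)C(C)(C)C)[C@]1(O)Cc2occc2C2(OCCO2)C[C@@]1(C)[C@H](C)[C@H](O[Si](C)(C)C(C)(C)C)C=C | intermediate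
26 | (6S,7S)-7-(3-hydroxyprop-1-en-2-yl)-6-[(2S,3R)-3-(tert-butyldimethylsilyloxy)pent-4-en-2-yl]-6-methyl-5,6,7,8-tetrahydrospiro[cyclohepta[b]furan-4,2'-[1,3]dioxolan]-7-ol | C=C(CO)[C@]1(O)Cc2occc2C2(OCCO2)C[C@@]1(C)[C@H](C)[C@H](O[Si](C)(C)C(C)(C)C)C=C | intermediate
27 | ring B/ring C/furan allylic diol (C5=C6; C19 hydroxyl; 7β-OTBS; 8β-Me; 9β-Me; 10α-OH; C12 dioxolane) | OCC1=C[C@@H](O[Si](C)(C)C(C)(C)C)[C@@H](C)[C@]2(C)CC3(OCCO3)c3ccoc3C[C@@]12O | intermediate
28 | [(tert-butyldimethylsilyl)oxy]acetaldehyde | CC(C)(C)[Si](C)(C)OCC=O | starting material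
29 | ethyl (triphenyl-λ5-phosphanylidene)acetate | CCOC(=O)C=P(c1ccccc1)(c1ccccc1)c1ccccc1 | starting material
30 | ethyl iodo(triphenyl-λ5-phosphanylidene)acetate | CCOC(=O)C(I)=P(c1ccccc1)(c1ccccc1)c1ccccc1 | intermediate
31 | ethyl (Z)-4-[(tert-butyldimethylsilyl)oxy]-2-iodobut-2-enoate | CC(C)(C)[Si](C)(C)OC/C=C(\I)C(=O)OCC | intermediate
32 | (Z)-4-[(tert-butyldimethylsilyl)oxy]-2-iodobut-2-enoic acid | CC(C)(C)[Si](C)(C)OC/C=C(\I)C(=O)O | intermediate
33 | Heck precursor: C19 (Z)-4-(silyloxy)-2-iodobut-2-enoate of 27 | CC(C)(C)[Si](C)(C)OC/C=C(\I)C(=O)OCC1=C[C@@H](O[Si](C)(C)C(C)(C)C)[C@@H](C)[C@]2(C)CC3(OCCO3)c3ccoc3C[C@@]12O | intermediate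
34 | (E)-alkylidene spirolactone on quaternary C5 with C6=C7 silyl enol ether | CC(C)(C)[Si](C)(C)OC/C=C1/C(=O)OC[C@]12C=C(O[Si](C)(C)C(C)(C)C)[C@@H](C)[C@]3(C)CC4(OCCO4)c4ccoc4C[C@@]23O | intermediate
35 | C7 ketone | CC(C)(C)[Si](C)(C)OC/C=C1/C(=O)OC[C@]12CC(=O)[C@@H](C)[C@]3(C)CC4(OCCO4)c4ccoc4C[C@@]23O | intermediate
36 | C7 lithium alkoxide (7β, axial) | [Li+].CC(C)(C)[Si](C)(C)OC/C=C1/C(=O)OC[C@]12C[C@@H]([O-])[C@@H](C)[C@]3(C)CC4(OCCO4)c4ccoc4C[C@@]23O | intermediate
37 | 7β-acetate with C2 silyl ether and C12 dioxolane | CC(C)(C)[Si](C)(C)OC/C=C1/C(=O)OC[C@]12C[C@@H](OC(C)=O)[C@@H](C)[C@]3(C)CC4(OCCO4)c4ccoc4C[C@@]23O | intermediate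
38 | C2 allylic alcohol with free C12 ketone | OC/C=C1/C(=O)OC[C@]12C[C@@H](OC(C)=O)[C@@H](C)[C@]3(C)CC(=O)c4ccoc4C[C@@]23O | intermediate
39 | C2 allylic bromide | BrC/C=C1/C(=O)OC[C@]12C[C@@H](OC(C)=O)[C@@H](C)[C@]3(C)CC(=O)c4ccoc4C[C@@]23O | intermediate
40 | C10 chloromagnesium alkoxide of 39 | BrC/C=C1/C(=O)OC[C@]12C[C@@H](OC(C)=O)[C@@H](C)[C@]3(C)CC(=O)c4ccoc4C[C@@]23O[Mg]Cl | intermediate
41 | CNP0329797.2 (7β-acetoxy-10α-hydroxy-12-oxo 18,19-olide with ring C closed between C1 and C16) | CC(=O)O[C@@H]1C[C@@]23COC(=O)C2=CC[C@H]2c4occc4C(=O)C[C@@](C)([C@@H]1C)[C@@]23O | target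

## Step count and least certain steps

Total step count: 25. Longest linear sequence: 21 steps (steps 1–6, 8–12, 14–16, 19–25).

**Step 20 (key step).** The most likely failure is that the alkenylpalladium intermediate never reaches C5. The ester prefers its s-trans rotamer, and C5 is a fully substituted alkene carbon next to the C10 carbinol, so ionisation of the allylic ester or loss of iodine by reduction can take over.

**Step 12.** The most likely failure is slow oxidative addition to the hindered, electron-rich 2-chlorofuran and slow reductive elimination from an eight-membered palladacycle, so that dechlorination or ketone self-condensation wins. The fallback activates C1 as an ester and closes ring C by acylation; it sets out from 17. Palladium-catalysed coupling of the chlorofuran with the Reformatsky reagent BrZnCH2CO2Me gives the furylacetate F1. NaH in THF then induces an intramolecular Claisen condensation of the ester enolate with the lactone carbonyl to give the β-keto ester F2 with the C7 hydroxyl released. Krapcho dealkoxycarbonylation (LiCl, wet DMSO, 130 °C) gives the hydroxy ketone F3, and silylation with TBSCl and imidazole rejoins the route at 20.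

**Step 14.** The most likely failure is proton transfer from the furfuryl C1 position to the alkenyl metal, or sluggish addition of a branched nucleophile to a neopentyl ketone, with incomplete facial control as a second concern. The fallback uses a smaller commercial nucleophile and adds the C19 oxygen afterwards; it sets out from 20. Isopropenylmagnesium bromide with LaCl3·2LiCl in THF at 0 °C gives the isopropenyl carbinol F4. Allylic hydroxylation of its methyl group with catalytic SeO2 and t-BuOOH rejoins the route at 26.

**Step 25.** The most likely failure is that proton transfers populate the C11 enolate or the γ-deprotonated lactone instead of the C1 carbanion, which scrambles the alkene geometry, or that the C10 oxygen attacks C2 despite the magnesium counter-ion. The fallback replaces alkylation by an aldol addition followed by deoxygenation; it sets out from 38. MnO2 oxidises the allylic alcohol to the enal F5, which has no acidic C2 hydrogens and whose hemiacetal with the C10 hydroxyl forms reversibly. LiN(SiMe3)2 in THF at −78 °C then closes ring A by vinylogous aldol addition of C1 to the aldehyde, giving the allylic alcohol F6. 1,1'-Thiocarbonyldiimidazole converts F6 into the thiocarbamate F7, and Barton–McCombie reduction (Bu3SnH, AIBN) rejoins the route at 41.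

## Further compounds

F1 | step 12 | methyl [3-(dioxolanyl)furan-2-yl]acetate lactone (C1 as ester-activated methylene) | C=C[C@H]1OC(=O)[C@@](C)(CC2(OCCO2)c2ccoc2CC(=O)OC)[C@@H]1C
F2 | step 12 | ring C β-keto ester with free C7 hydroxyl | COC(=O)C1c2occc2C2(OCCO2)C[C@@](C)([C@H](C)[C@H](O)C=C)C1=O
F3 | step 12 | ring C ketone with free C7 hydroxyl | O=C1Cc2occc2C2(OCCO2)C[C@@]1(C)[C@H](C)[C@H](O)C=C
F4 | step 14 | C10 isopropenyl carbinol of ring C | CC(=C)[C@]1(O)Cc2occc2C2(OCCO2)C[C@@]1(C)[C@H](C)[C@H](O[Si](C)(C)C(C)(C)C)C=C
F5 | step 25 | C2 enal | O=C/C=C1/C(=O)OC[C@]12C[C@@H](OC(C)=O)[C@@H](C)[C@]3(C)CC(=O)c4ccoc4C[C@@]23O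
F6 | step 25 | 2-hydroxy derivative of the target (ring A closed by aldol) | CC(=O)O[C@@H]1C[C@@]23COC(=O)C2=CC(O)[C@H]2c4occc4C(=O)C[C@@](C)([C@@H]1C)[C@@]23O
F7 | step 25 | C2 O-(imidazol-1-ylcarbonothioyl) derivative of F6 | CC(=O)O[C@@H]1C[C@@]23COC(=O)C2=CC(OC(=S)n4ccnc4)[C@H]2c4occc4C(=O)C[C@@](C)([C@@H]1C)[C@@]23O
A1 | alternative 1 | furan-fused cycloheptanone (ring C, C10 ketone, C12 dioxolane) carrying the C9 arm | O=C1Cc2occc2C2(OCCO2)C[C@@]1(C)[C@H](C)[C@H](O[Si](C)(C)C(C)(C)C)C[C@@H](CO[Si](C)(C)C(C)(C)C)C(=O)OC
A2 | alternative 1 | C10 silyl enol ether with ring C still open (furan C16–H free) | C=C(O[Si](C)(C)C(C)(C)C)[C@@](C)(CC1(OCCO1)c1ccoc1)[C@H](C)[C@H](O[Si](C)(C)C(C)(C)C)C[C@@H](CO[Si](C)(C)C(C)(C)C)C(=O)OC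
A3 | alternative 2 | exo 7-oxanorbornene cycloadduct (oxygen bridge from C10 to C3) | O=C1OC[C@@]23C[C@@H](O[Si](C)(C)C(C)(C)C)[C@@H](C)[C@](C)(CCO[Si](C)(C)C(C)(C)C)[C@@]2(O4)C=C[C@H]4[C@@H]13
A4 | alternative 2 | 2-alkylfuran tethered to the C4=C5 butenolide | O=C1OCC(C[C@@H](O[Si](C)(C)C(C)(C)C)[C@@H](C)[C@](C)(CCO[Si](C)(C)C(C)(C)C)c2ccco2)=C1
A5 | alternative 3 | ring A/ring B ketol with C2 ketone, C3=C4 ester and 3-bromofuryl on C1 | COC(=O)C1=CC(=O)[C@@H](c2occc2Br)[C@]2(O)[C@@](C)(CC(OC)OC)[C@H](C)[C@H](O[Si](C)(C)C(C)(C)C)C[C@@]12CO[Si](C)(C)C(C)(C)C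
A6 | alternative 3 | ring B ketone (C10 ketone, C5–H, C12 as dimethyl acetal) | O=C1C(CO[Si](C)(C)C(C)(C)C)C[C@@H](O[Si](C)(C)C(C)(C)C)[C@@H](C)[C@]1(C)CC(OC)OC
A7 | alternative 3 | methyl 5-(3-bromofuran-2-yl)-4-oxopent-2-ynoate | COC(=O)C#CC(=O)Cc1occc1Br
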